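The earlier runs and the new flask were computed for an exercise, and the scatter is random.

Late in each of these flasks the feed of Q is over and the volume has stopped growing, so D then meets Q diluted by the whole of the feed.

| flask | D | Q | Z | remark | time |
|---|---|---|---|---|---|
| larch | 0.10 M | 1.1 equiv (fed, over 6.0 min) | 18 mM (held) | run made earlier; the fed solution adds 1.0 times the starting volume |  |
| birch | 0.10 M | 1.7 equiv (fed, over 6.0 min) | 18 mM (held) | run made earlier; the fed solution adds 1.0 times the starting volume |  |
| Thursday's | 0.10 M | 1.30 equiv (fed, over 6.0 min) | 18 mM (held) | the fed solution adds 1.0 times the starting volume | 15 min |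
| Friday's | 0.10 M | 2.60 equiv (fed, over 6.0 min) | 18 mM (held) | the fed solution adds 1.0 times the starting volume | 15 min |

- larch (time / min: D / %, J / %): 0.667: 100.0, 0; 2.00: 98.4, 1.7; 4.00: 95.8, 3.6; 5.00: 94.3, 6.0; 8.00: 87.9, 11.5
- birch (time / min: D / %, J / %): 1.50: 99.2, 0.6; 3.00: 96.2, 4.0; 5.00: 91.0, 9.4; 6.00: 88.2, 11.8; 8.00: 82.3, 17.8

(each reading ± 0.3 percentage points)

- part of the D that has reacted at the end, Thursday's
- part of the D that has reacted at the end, Friday's
- what raising the equivalents of Q from its lowest to its highest value here does to the part of the D that has reacted (changes below 5 percentage points count as none) (no change / it falls / it rises)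

- amounts are per litre of the starting volume; all of the dose is in the solution fed
- at the start none of L is dissolved
- steps thought possible: D + Q -> X + J; Q + X <-> E; X + L <-> G; Z <-> L

D and Q give J and X. X may pair reversibly with Q as E or with L as G, and L dissolves from the held gas Z.

My zero of the scale is the bare case: pseudo-first-order loss of D against Q as fed, with no side step. Dilution leaves D's remaining fraction alone, so minus its log grows as the equivalents times a weighted time τ, measured against the charge of Q in the starting volume. The feed counts for 1.84 min, and each later minute counts half, so τ is 2.84 min at 8.00 min and 6.34 min at 15 min. Birch at 8.00 min gives 0.0403 min⁻¹, the log loss per equivalent and per minute of τ.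

One run proves little, but larch gives 0.0413 min⁻¹, and one reading's scatter moves that by 0.00109 min⁻¹. The bare case then puts Thursday's at 28.3% and Friday's at 48.6%.

Yet D eats Q one for one: on this estimate, 21.8% of Thursday's charge and 18.7% of Friday's by the end. That loss builds up over the run, so I take off half of it, which gives 25.6% and 45.3%. Suppose every X held a further Q as E: then the figures are 22.9% and 41.8%. Even crossing the pessimistic Friday with the bare-case Thursday, the gap of 13 percentage points exceeds 5 points, so I expect a rise.

The forecast says 26% and 44%, one point under my Friday's, and it rises: “I shade the estimates slightly down”.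

The flasks give 26.7% and 46.4%; it rises, by 20 points.

    D + Q → X + J (k = 0.00718 M⁻¹ s⁻¹)
    Q + X ⇌ E, settled at all times (K = 2780 M⁻¹)
    X + L ⇌ G, settled at all times (K = 93000 M⁻¹)
    Z ⇌ L, rate k4*(csat - [L]) (kL = 0.277 s⁻¹)

Friday's stands above Thursday's because of its equivalents: with Thursday's charge it gives 26.7%, not 46.4%. Its log loss is 2.01 times Thursday's, for 2.00 times the equivalents, and 0.0403 min⁻¹ with the drawdown had put Friday's at 45.3%. For a neighbour of Friday's charged with 4.40 equiv, the same reckoning leaves 35.4% of D, and that flask holds 34.5%.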